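## Structural features

The target is a fully substituted furan-2(5H)-one (butenolide: O1, C2 carbonyl, C3 with OMe, C4 with a 3,4-dihydroxyphenyl ring, C5 quaternary). Its C5 carries a methyl ester and, through one methylene group, C6' of a 2,2-dimethylchroman-3-ol (chroman atoms primed). Read from the SMILES, the two stereocentres are C5 (S) and C3' (R). They are not neighbours but six bonds apart (C5–CH2–C6'–C5'–C4a'–C4'–C3'), so neither can steer the other and each must be set by a reagent. The fragile groups are the free catechol (air oxidation), the lactone and the methyl ester on one carbon (hydroxide, alkoxide exchange), the allylic C5–O1 bond, and the chromanol hydroxyl next to the tertiary ether carbon C2' (dehydration or ring contraction in strong acid). The real difficulty is C5, an oxygen-bearing quaternary stereocentre without hydrogen whose two carbon substituents, the ester carbon and C4, are both at the carboxyl oxidation level. The key step uses exactly this: C5 with CO2Me and C4 is the central carbon of a 2-oxymalonate, and O1–C2–C3(OMe) is a methoxyacetyl group on the C5 oxygen. The C3–C4 bond is therefore a Dieckmann bond to one of two equivalent ester groups, and the oxygen left on C4 is the handle for attaching the catechol ring.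

## Logic of the disconnections

22 to 21: the three O–benzyl bonds (two on the catechol, one on O3') are cut. Catechol and secondary alcohol cannot pass through enolate chemistry, sulfonylation and cross-coupling unprotected, and one kind of protecting group allows one final operation. The demand is a hydrogenolysis that spares the C3=C4 bond and the allylic C5–O1 bond.

21 to 19 and 20: the C4–aryl bond is cut. This removes the whole catechol ring as a separate, simple partner and makes the route convergent. The forward coupling must succeed at a C4 flanked by the quaternary C5 and the C3 methoxy group, without base damage to ester and lactone.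

19 to 18: the O–S bond on the C4 oxygen is cut, which returns the enol. The forward step must sulfonylate at this oxygen only, which is why no other hydroxyl may be free.

18 to 15 (through 17 and 16): the C3–C4 bond is cut. This one cut opens the butenolide ring and removes the C5 stereocentre, leaving an open-chain compound whose C5 is not a stereocentre. The forward step must deprotonate only the methoxyacetyl CH2, choose one of two ester groups under control of a chiral base, and end irreversibly.

15 to 14 and 11: the C5–CH2 bond is cut. It divides the molecule into the chroman half and a three-carbon malonate half, and the forward reaction is a malonate alkylation. The demand is C-alkylation of a stabilised anion by a labile benzylic electrophile without migration of the acyl group.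

14 to 12 and 13: the C5–O bond is cut. Both pieces are commercial, and the forward step is a substitution by a carboxylate, which must not act as a base towards 12.

11 to 10 to 9: the C–Br bond is exchanged for C–OH, and the CH2OH carbon is raised to the ester level. The ester is the form of the one-carbon handle that survives the oxidation and the base of the earlier steps. The demand is that 11 be used as soon as it is made.

9 to 8 to 7 to 6: the O–benzyl bond is cut, then a C4'–H bond is replaced by the C4'–O bond of an epoxide, and the epoxide is taken back to the C3'=C4' alkene. This traces C3' to a catalytic enantioselective epoxidation of a cis-alkene. The demands are face selectivity from the catalyst and cleavage of the benzylic C–O bond only.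

6 to 3 (through 5 and 4) to 1 and 2: the C4'–C4a' bond and the O1'–C2' bond are cut, then the aryl O–C bond. The pyran ring thus comes from a simple para-substituted phenol and a five-carbon propargylic unit. The forward steps need an O-alkylation at a tertiary carbon and a thermal rearrangement; because the two ortho positions of 3 are equivalent there is no regiochemical question.

## Other disconnections considered

Alternative 1: The cut is through C4'–C4a' and O1'–C2' of the pyran ring, made late, on the complete butenolide. Heating the aryl propargyl ether A1 would start a Claisen shift, a 1,5-hydrogen shift and an oxa-6π ring closure to give chromene A2. Epoxidation with (R,R)-(salen)MnCl would then give epoxide A3, and one hydrogenolysis could open the benzylic C4'–O bond and remove both catechol benzyl groups, giving 22.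
- In favour: the cascade is a well-known thermal process with no regiochemical ambiguity. C3' never needs a protecting group. The end-game is shorter than triflation, coupling and deprotection followed by nothing else; on protecting-group and end-game economy this plan is the better one.
- Against: it leaves the hard problem, C5, untouched. A1 must already hold the C5 stereocentre and needs its own asymmetric step, most plausibly the same Dieckmann selection on a simpler malonate. The terminal alkyne C–H is about as acidic as the ester α-C–H, so the propargyl ether cannot be carried through the enolate step and must be installed late on a phenol that is protected until then, which returns the steps saved. The full butenolide with its quaternary ester must also stand about 180 °C.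
- Comparison: mechanistically its key step is safer than the chosen one, being fully precedented pericyclic chemistry. Structurally it solves the easier half of the molecule. The chosen route uses the same cascade anyway, early and cheaply, in step 2.

Alternative 2: The cut is through C5'–C6', C7'–C8' and C8a'–C4a' of the chroman benzene ring. Cp*RuCl(cod) would join the C5-propargyl butenolide A4 with the silyl ynol ether 1,7-diyne A5 in a [2+2+2] cycloaddition, giving A6 with the benzene and dihydropyran rings formed together. Removal of the silyl group from C8' would give 21.
- In favour: high convergence and neutral conditions that suit ester and lactone. The bulky silyl terminus should direct the meta relation of the substituents. The C5 problem is moved to A4, a small compound in which the two ester groups of the malonate precursor would be truly enantiotopic; on convergence this plan is the better one.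
- Against: 1,7-diynes close less readily than 1,6-diynes. A terminus that is both a bulky silyl alkyne and an ynol ether lies outside the usual substrate range. A4 can oligomerise with itself. A5 needs a multi-step enantioselective synthesis including an alkynyl ether of a tertiary alcohol. The aryl–silicon bond must be cleaved in an extra step under acid or fluoride that the lactone and ethers may not tolerate.
- Comparison: its key step is of a known reaction type applied to an untested substrate class, so it is no safer than the chosen one. C5 still needs an asymmetric step. The step count is clearly higher.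

Alternative 3: The cut is through C4–aryl, C3–C2 and O1–C2 of the butenolide. The propargylic hydroxy acid A7, as its magnesium alkoxide and carboxylate, would direct anti addition of the aryl Grignard reagent A8 to C4, leaving magnesium on C3 in a five-membered chelate. Carboxylation of the C3–Mg bond and acidification would close the lactone to acid A9, and methylation of the acid would give 21.
- In favour: three bonds and the whole ring form in one flask without palladium or a triflate. The natural polarity of an ynol ether (metal on the oxygen-bearing carbon) agrees with the direction imposed by the alkoxide. After the key step only esterification and hydrogenolysis remain, one step fewer than in the chosen route; on downstream step count it is the better plan. Its key step is of a known type (directed anti-carbomagnesiation of propargylic alcohols, then carboxylation), so on mechanistic precedent it is the equal or better.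
- Against: C5 must be set beforehand as a tertiary propargylic alcohol carrying both a carboxyl and a methoxyethynyl group, for which no dependable enantioselective access exists. The fully substituted carbinol is the least favourable case for the directed addition. The neighbouring carboxylate competes for magnesium, and the tertiary alkoxide can lose the alkynyl group by retro-addition on heating.
- Comparison: both plans see C5 as a tartronate-type carbon. The chosen plan makes the stereocentre in the ring-forming step from a cheap symmetric malonate. This alternative moves the stereochemical problem to an earlier step and leaves it unsolved there.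

Key step: step 10

## Assumptions and design remarks

- Configuration: the target is taken as (5S) at the butenolide and (3R) at the chroman, as read from the SMILES; all intermediates are drawn to match.
- Phenol building block: methyl 4-hydroxybenzoate is used, not an aldehyde. An aryl aldehyde is not safe under hypochlorite epoxidation, whereas the ester is, and it costs the same single reduction step later.
- Epoxidation catalyst: (R,R)-(salen)MnCl stands for chloro[(R,R)-N,N'-bis(3,5-di-tert-butylsalicylidene)cyclohexane-1,2-diaminato]manganese, a complex of trivalent manganese. Assumption: it gives the (3R,4R)-epoxide, by analogy with the 6-cyano chromene, for which the (S,S)-complex gives the (3S,4S)-epoxide. If the sense is opposite, the enantiomeric complex is used.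
- Base for the key step: a catalytic chiral Brønsted base is ruled out. The methoxyacetyl C–H is far too weakly acidic for an amine base, and the tetronic acid product (pKa near 4) would neutralise any base as it forms. A chiral lithium amide is therefore used in stoichiometric amount.
- Class of ring closure: the closure is strictly a 5-(enolendo)-exo-trig process, not a plain 5-exo-trig one.
- Precursor design: the two methyl esters are kept, because one becomes the CO2Me of the target and the leaving group ends as inert methanol. The benzyl ether on O3' removes the only O–H and falls in the last step. The quaternary malonate carbon leaves a single enolisable site.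
- Assumption on the key step: the sense of induction of the tetramine base cannot be predicted. The enantiomer used is assumed to be the one with which the (5S) epimer predominates.

## Route

Step 1
Reactants: 1 methyl 4-hydroxybenzoate; 2 3-chloro-3-methylbut-1-yne
Product: 3 methyl 4-[(2-methylbut-3-yn-2-yl)oxy]benzoate
Conditions: DBU, CuCl2·2H2O (cat.), MeCN, 0 °C to rt
Reagents that add atoms: none
Why: Copper-catalysed O-propargylation of a phenol by a tertiary propargylic chloride, which proceeds through a copper-bound propargyl electrophile and avoids the elimination that plain SN2 conditions cause at a tertiary carbon. No stereocentre is involved.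

Step 2
Reactants: 3 methyl 4-[(2-methylbut-3-yn-2-yl)oxy]benzoate
Product: 6 methyl 2,2-dimethyl-2H-chromene-6-carboxylate, via allenylphenol 4 (not isolated), via ortho-quinone methide 5 (not isolated)
Conditions: N,N-diethylaniline, 190 °C
Reagents that add atoms: none
Why: Aromatic propargyl Claisen rearrangement: the [3,3] shift and tautomerisation give 4, a 1,5-hydrogen shift gives 5, and oxa-6π electrocyclisation closes the pyran ring. The two ortho positions of 3 are equivalent, so only one chromene can form.

Step 3
Reactants: 6 methyl 2,2-dimethyl-2H-chromene-6-carboxylate
Product: 7 methyl (3R,4R)-3,4-epoxy-2,2-dimethylchroman-6-carboxylate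
Conditions: (R,R)-(salen)MnCl (3 mol %), 4-phenylpyridine N-oxide, aq. NaOCl (pH 11.3), CH2Cl2, 0 °C
Reagents that add atoms: sodium hypochlorite, [Na+].[O-]Cl
Why: Jacobsen–Katsuki epoxidation of a cis-alkene conjugated to an arene; 2,2-dimethylchromenes with an electron-withdrawing group at C6' are the model substrate class, and the ester is inert to hypochlorite. The (R,R)-complex should deliver oxygen to the face that gives the (3R,4R)-epoxide, which fixes C3'; C4' loses its stereochemistry in step 4.

Step 4
Reactants: 7 methyl (3R,4R)-3,4-epoxy-2,2-dimethylchroman-6-carboxylate
Product: 8 methyl (3R)-3-hydroxy-2,2-dimethylchroman-6-carboxylate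
Conditions: H2 (1 atm), Pd/C, EtOAc, rt
Reagents that add atoms: none
Why: Hydrogenolysis of the benzylic C4'–O bond of an aryl epoxide (the styrene oxide to 2-arylethanol reaction type) leaves the C3'–O bond untouched, so the (3R) configuration is carried over. Ester and arene are inert under these conditions.

Step 5
Reactants: 8 methyl (3R)-3-hydroxy-2,2-dimethylchroman-6-carboxylate
Product: 9 methyl (3R)-3-(benzyloxy)-2,2-dimethylchroman-6-carboxylate
Conditions: NaH, BnBr, Bu4NI (cat.), THF–DMF, 0 °C to rt
Reagents that add atoms: benzyl bromide, BrCc1ccccc1
Why: Williamson etherification of the secondary alkoxide with iodide catalysis. The benzyl group removes the only O–H before steps 10 and 11 and falls together with the catechol benzyl ethers in step 13.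

Step 6
Reactants: 9 methyl (3R)-3-(benzyloxy)-2,2-dimethylchroman-6-carboxylate
Product: 10 [(3R)-3-(benzyloxy)-2,2-dimethylchroman-6-yl]methanol
Conditions: LiAlH4, THF, 0 °C
Reagents that add atoms: none
Why: Hydride reduction of an aryl methyl ester to the benzylic alcohol; the benzyl ether, the aryl ether and C3' are not affected.

Step 7
Reactants: 10 [(3R)-3-(benzyloxy)-2,2-dimethylchroman-6-yl]methanol
Product: 11 (3R)-3-(benzyloxy)-6-(bromomethyl)-2,2-dimethylchroman
Conditions: PBr3, Et2O, 0 °C; used crude
Reagents that add atoms: phosphorus tribromide, BrP(Br)Br
Why: Conversion of an electron-rich benzylic alcohol into the bromide through its phosphite ester, with SN2 displacement by bromide. The para-alkoxybenzyl bromide is labile and is taken on without chromatography.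

Step 8
Reactants: 12 dimethyl 2-bromomalonate; 13 methoxyacetic acid
Product: 14 dimethyl 2-(2-methoxyacetoxy)malonate
Conditions: 13, KHCO3, DMF, rt; then 12, rt
Reagents that add atoms: none
Why: SN2 displacement of the doubly activated bromide by a carboxylate, a known way to acyloxymalonates. The carboxylate is made with hydrogencarbonate so that no base strong enough to deprotonate 12 is present.

Step 9
Reactants: 14 dimethyl 2-(2-methoxyacetoxy)malonate; 11 (3R)-3-(benzyloxy)-6-(bromomethyl)-2,2-dimethylchroman
Product: 15 dimethyl 2-{[(3R)-3-(benzyloxy)-2,2-dimethylchroman-6-yl]methyl}-2-(2-methoxyacetoxy)malonate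
Conditions: NaH, THF–DMF, 0 °C; then 11, 0 °C to rt
Reagents that add atoms: none
Why: Malonic ester alkylation: the malonate C–H of 14 is by far its most acidic site, and after deprotonation this carbon attacks the reactive benzylic bromide to give the quaternary carbon, which is not yet a stereocentre. At 0 °C the stabilised anion should alkylate faster than its acyl group can shift from oxygen to carbon.

Step 10
Reactants: 15 dimethyl 2-{[(3R)-3-(benzyloxy)-2,2-dimethylchroman-6-yl]methyl}-2-(2-methoxyacetoxy)malonate
Product: 18 (5S)-5-{[(3R)-3-(benzyloxy)-2,2-dimethylchroman-6-yl]methyl}-4-hydroxy-3-methoxy-5-(methoxycarbonyl)furan-2(5H)-one, via lithium enolate 16 (not isolated), via lithium tetronate 17 (not isolated)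
Conditions: C2-symmetric N1,N3-bis[1-phenyl-2-(piperidin-1-yl)ethyl]propane-1,3-diamine (1.1 equiv, whichever enantiomer leads to the 5S epimer), n-BuLi (2.2 equiv), THF, 0 °C; then 15, –78 to –40 °C; 1 M aq. HCl
Reagents that add atoms: none
Why: Proposed new method: one N–Li unit of the chiral dilithium amide removes a proton from the methoxyacetyl CH2 of 15, the only acidic C–H, to give lithium enolate 16, which should stay bound to the second, still lithiated nitrogen of the tetramine in a mixed aggregate. The enolate carbon (C3) adds to one of the two CO2Me groups, methoxide leaves, and the 2,4-dione so formed is deprotonated at once to lithium tetronate 17, which gives 18 on acidification. The closest known reaction type is the Dieckmann closure of alkoxyacetates of α-hydroxy esters to 3-alkoxytetronic acids with achiral lithium amides; the new element is the choice between two ester groups by a chiral lithium amide, which leans on known enantioselective C–C bond formation of lithium enolates in mixed aggregates with such amides and on known desymmetrisations of prochiral malonic diesters. The butenolide ring closes by attack on an exocyclic ester carbonyl with the enolate C=C inside the new ring, a 5-(enolendo)-exo-trig closure, formally disfavoured for enolates but the established mode of tetronic acid formation from α-acyloxy esters. The new stereocentre C5 is controlled by the chiral amide alone, because C3' is six bonds away and makes the two ester groups diastereotopic only in a formal sense. The step needs group selectivity between the two ester carbonyls and chemoselectivity for C-acylation: the quaternary malonate carbon excludes a Chan-type acyl shift and any second enolisation site, the benzyl ether leaves no O–H, and the immediate, irreversible formation of 17 keeps the kinetic choice from being lost through retro-Claisen opening.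

Step 11
Reactants: 18 (5S)-5-{[(3R)-3-(benzyloxy)-2,2-dimethylchroman-6-yl]methyl}-4-hydroxy-3-methoxy-5-(methoxycarbonyl)furan-2(5H)-one
Product: 19 (5S)-5-{[(3R)-3-(benzyloxy)-2,2-dimethylchroman-6-yl]methyl}-3-methoxy-5-(methoxycarbonyl)-4-[(trifluoromethylsulfonyl)oxy]furan-2(5H)-one
Conditions: Tf2O, iPr2NEt, CH2Cl2, –78 °C
Reagents that add atoms: trifluoromethanesulfonic anhydride, O=S(=O)(OS(=O)(=O)C(F)(F)F)C(F)(F)F
Why: O-Sulfonylation of the enolic hydroxyl of a tetronic acid (a vinylogous carboxylic acid) gives the enol triflate, the usual activation of tetronic acids for cross-coupling. C5 is quaternary and cannot epimerise.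

Step 12
Reactants: 19 (5S)-5-{[(3R)-3-(benzyloxy)-2,2-dimethylchroman-6-yl]methyl}-3-methoxy-5-(methoxycarbonyl)-4-[(trifluoromethylsulfonyl)oxy]furan-2(5H)-one; 20 3,4-bis(benzyloxy)phenylboronic acid
Product: 21 (5S)-4-[3,4-bis(benzyloxy)phenyl]-5-{[(3R)-3-(benzyloxy)-2,2-dimethylchroman-6-yl]methyl}-3-methoxy-5-(methoxycarbonyl)furan-2(5H)-one
Conditions: Pd(PPh3)4 (5 mol %), K3PO4, KBr, 1,4-dioxane, 85 °C
Reagents that add atoms: none
Why: Suzuki–Miyaura coupling: the electron-poor enol triflate adds readily to zerovalent palladium, and transmetalation with the boronate followed by reductive elimination forms the C4–aryl bond. Phosphate in dioxane is chosen to spare the methyl ester and the lactone, and KBr keeps the catalyst alive in the presence of triflate.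

Step 13
Reactants: 21 (5S)-4-[3,4-bis(benzyloxy)phenyl]-5-{[(3R)-3-(benzyloxy)-2,2-dimethylchroman-6-yl]methyl}-3-methoxy-5-(methoxycarbonyl)furan-2(5H)-one
Product: 22 (5S)-4-(3,4-dihydroxyphenyl)-5-{[(3R)-3-hydroxy-2,2-dimethylchroman-6-yl]methyl}-3-methoxy-5-(methoxycarbonyl)furan-2(5H)-one
Conditions: H2 (1 atm), Pd(OH)2/C, EtOAc–MeOH, rt
Reagents that add atoms: none
Why: Hydrogenolysis of the two aryl benzyl ethers and the secondary alkyl benzyl ether in one operation. The tetrasubstituted, aryl-conjugated C3=C4 bond and the C5–O1 bond at a quaternary carbon are expected to react much more slowly, and no stereocentre is touched.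

## Compound list

1 | methyl 4-hydroxybenzoate | COC(=O)c1ccc(O)cc1 | starting material
2 | 3-chloro-3-methylbut-1-yne | CC(C)(Cl)C#C | starting material
3 | methyl 4-[(2-methylbut-3-yn-2-yl)oxy]benzoate | COC(=O)c1ccc(OC(C)(C)C#C)cc1 | intermediate
4 | methyl 4-hydroxy-3-(3-methylbuta-1,2-dien-1-yl)benzoate | COC(=O)c1ccc(O)c(C=C=C(C)C)c1 | intermediate (not isolated)
5 | methyl 3-(3-methylbut-2-en-1-ylidene)-4-oxocyclohexa-1,5-diene-1-carboxylate | COC(=O)C1=CC(=CC=C(C)C)C(=O)C=C1 | intermediate (not isolated)
6 | methyl 2,2-dimethyl-2H-chromene-6-carboxylate | COC(=O)c1ccc2c(c1)C=CC(C)(C)O2 | intermediate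
7 | methyl (3R,4R)-3,4-epoxy-2,2-dimethylchroman-6-carboxylate | COC(=O)c1ccc2c(c1)[C@H]3O[C@H]3C(C)(C)O2 | intermediate
8 | methyl (3R)-3-hydroxy-2,2-dimethylchroman-6-carboxylate | COC(=O)c1ccc2c(c1)C[C@@H](O)C(C)(C)O2 | intermediate
9 | methyl (3R)-3-(benzyloxy)-2,2-dimethylchroman-6-carboxylate | COC(=O)c1ccc2c(c1)C[C@@H](OCc3ccccc3)C(C)(C)O2 | intermediate
10 | [(3R)-3-(benzyloxy)-2,2-dimethylchroman-6-yl]methanol | OCc1ccc2c(c1)C[C@@H](OCc3ccccc3)C(C)(C)O2 | intermediate
11 | (3R)-3-(benzyloxy)-6-(bromomethyl)-2,2-dimethylchroman | BrCc1ccc2c(c1)C[C@@H](OCc3ccccc3)C(C)(C)O2 | intermediate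
12 | dimethyl 2-bromomalonate | COC(=O)C(Br)C(=O)OC | starting material
13 | methoxyacetic acid | COCC(=O)O | starting material
14 | dimethyl 2-(2-methoxyacetoxy)malonate | COCC(=O)OC(C(=O)OC)C(=O)OC | intermediate
15 | dimethyl 2-{[(3R)-3-(benzyloxy)-2,2-dimethylchroman-6-yl]methyl}-2-(2-methoxyacetoxy)malonate | COCC(=O)OC(Cc1ccc2c(c1)C[C@@H](OCc3ccccc3)C(C)(C)O2)(C(=O)OC)C(=O)OC | intermediate
16 | lithium enolate of the methoxyacetyl group of 15 | [Li+].[O-]C(=COC)OC(Cc1ccc2c(c1)C[C@@H](OCc3ccccc3)C(C)(C)O2)(C(=O)OC)C(=O)OC | intermediate (not isolated)
17 | lithium salt of 18 (lithium tetronate, charge on the C4 oxygen) | [Li+].COC(=O)[C@@]1(Cc2ccc3c(c2)C[C@@H](OCc4ccccc4)C(C)(C)O3)OC(=O)C(OC)=C1[O-] | intermediate (not isolated)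
18 | (5S)-5-{[(3R)-3-(benzyloxy)-2,2-dimethylchroman-6-yl]methyl}-4-hydroxy-3-methoxy-5-(methoxycarbonyl)furan-2(5H)-one | COC(=O)[C@@]1(Cc2ccc3c(c2)C[C@@H](OCc4ccccc4)C(C)(C)O3)OC(=O)C(OC)=C1O | intermediate
19 | (5S)-5-{[(3R)-3-(benzyloxy)-2,2-dimethylchroman-6-yl]methyl}-3-methoxy-5-(methoxycarbonyl)-4-[(trifluoromethylsulfonyl)oxy]furan-2(5H)-one | COC(=O)[C@@]1(Cc2ccc3c(c2)C[C@@H](OCc4ccccc4)C(C)(C)O3)OC(=O)C(OC)=C1OS(=O)(=O)C(F)(F)F | intermediate
20 | 3,4-bis(benzyloxy)phenylboronic acid | OB(O)c1ccc(OCc2ccccc2)c(OCc2ccccc2)c1 | starting material
21 | (5S)-4-[3,4-bis(benzyloxy)phenyl]-5-{[(3R)-3-(benzyloxy)-2,2-dimethylchroman-6-yl]methyl}-3-methoxy-5-(methoxycarbonyl)furan-2(5H)-one | COC(=O)[C@@]1(Cc2ccc3c(c2)C[C@@H](OCc4ccccc4)C(C)(C)O3)OC(=O)C(OC)=C1c1ccc(OCc2ccccc2)c(OCc2ccccc2)c1 | intermediate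
22 | (5S)-4-(3,4-dihydroxyphenyl)-5-{[(3R)-3-hydroxy-2,2-dimethylchroman-6-yl]methyl}-3-methoxy-5-(methoxycarbonyl)furan-2(5H)-one, that is methyl (2S)-3-(3,4-dihydroxyphenyl)-2-{[(3R)-3-hydroxy-2,2-dimethyl-3,4-dihydro-2H-chromen-6-yl]methyl}-4-methoxy-5-oxo-2,5-dihydrofuran-2-carboxylate | COC(=O)[C@@]1(Cc2ccc3c(c2)C[C@@H](O)C(C)(C)O3)OC(=O)C(OC)=C1c1ccc(O)c(O)c1 | target

## Step count and least certain steps

Total: 13 steps. Longest linear sequence: 12 steps (steps 1 to 7 and 9 to 13, from 1 to 22). Step 8 is a one-step side branch.

Step 10 (key step, proposed new method). The most likely failure is poor discrimination between the two ester groups, because the enolate may cyclise outside the chiral aggregate or before the aggregate has settled. Closure may also be slow for the enolendo geometry, so that warming is needed and selectivity falls. A further risk is fragmentation of the enolate by loss of the tartronate alkoxide with ketene formation. The fallback uses known chemistry and sets out from 15. The ring is closed with achiral LiN(SiMe3)2 in THF, the ordinary Dieckmann synthesis of 3-alkoxytetronic acids, which should give the mixture of both C5 epimers of the tetronic acid F1. Because C3' is fixed, these are diastereomers. The mixture is converted with 1-phenylethylamine into its salt, using the amine enantiomer that crystallises with the (5S) epimer, and fractional crystallisation (or chromatography on a chiral stationary phase if the salts do not differ enough) should give the 1-phenylethylammonium salt of the (5S) acid F2. Acidification returns to the route at 18. The price is at most half of the material.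

Step 3. Face selectivity may be lower than for the cyano analogue, or the catalyst may be destroyed by oxidation before conversion is complete; either would lower the enantiomeric purity of everything that follows. The fallback sets out from 6. Epoxidation with mCPBA gives the racemic epoxide, methyl 3,4-epoxy-2,2-dimethylchroman-6-carboxylate F3. Hydrogenolysis as in step 4 gives the racemic alcohol, methyl 3-hydroxy-2,2-dimethylchroman-6-carboxylate F4. Dess–Martin oxidation gives the ketone, methyl 2,2-dimethyl-3-oxochroman-6-carboxylate F5. Corey–Bakshi–Shibata reduction with the (S)-2-methyl-oxazaborolidine and BH3·SMe2 then treats the quaternary C2' as the large group and should give the (3R) alcohol, returning to the route at 8. The stereocentre is then set by ketone reduction and not by epoxidation.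

Step 9. The labile bromide may decompose by self-alkylation or solvolysis before the hindered, stabilised anion captures it, and the acyl group of the anion may shift from oxygen to carbon or be lost. The fallback sets out from 11. Alkylation of excess sodium dimethyl malonate, a smaller and more reactive nucleophile, gives dimethyl 2-{[(3R)-3-(benzyloxy)-2,2-dimethylchroman-6-yl]methyl}malonate F6. Hydroxylation of its sodium enolate with 2-(phenylsulfonyl)-3-phenyloxaziridine gives dimethyl 2-{[(3R)-3-(benzyloxy)-2,2-dimethylchroman-6-yl]methyl}-2-hydroxymalonate F7. Acylation with methoxyacetyl chloride, pyridine and DMAP returns to the route at 15. The oxygen is thus introduced after the carbon–carbon bond and not before.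

Step 12. Transmetalation and reductive elimination at the hindered C4 may be slow. Base-induced S–O cleavage of the triflate back to the tetronate and protodeboronation of the electron-rich boronic acid then compete. The fallback sets out from 19 and is a base-free Negishi coupling. 1,2-Bis(benzyloxy)-4-bromobenzene F8 is converted by bromine–lithium exchange with n-BuLi and addition of ZnCl2 into [3,4-bis(benzyloxy)phenyl]zinc chloride F9. This is coupled with 19 using Pd(PPh3)4 in THF and returns to the route at 21.

Step 13. Cleavage of the hindered secondary benzyl ether may lag behind that of the aryl benzyl ethers. Forcing it invites hydrogenolysis of the allylic C5–O1 bond or saturation of the C3=C4 bond. The fallback sets out from 21 and replaces reduction by Lewis acid cleavage: BCl3 with pentamethylbenzene as benzyl cation scavenger in CH2Cl2 at –78 °C, which should leave the methyl ether, the ester and the lactone and returns to the route at 22.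

## Further compounds

F1 | step 10 | 5-{[(3R)-3-(benzyloxy)-2,2-dimethylchroman-6-yl]methyl}-4-hydroxy-3-methoxy-5-(methoxycarbonyl)furan-2(5H)-one, mixture of both C5 epimers | COC(=O)C1(Cc2ccc3c(c2)C[C@@H](OCc4ccccc4)C(C)(C)O3)OC(=O)C(OC)=C1O
F2 | step 10 | 1-phenylethylammonium salt of 18 (one enantiomer of the amine; the structure does not show its hand) | CC([NH3+])c1ccccc1.COC(=O)[C@@]1(Cc2ccc3c(c2)C[C@@H](OCc4ccccc4)C(C)(C)O3)OC(=O)C(OC)=C1[O-]
F3 | step 3 | methyl 3,4-epoxy-2,2-dimethylchroman-6-carboxylate, racemic | COC(=O)c1ccc2c(c1)C3OC3C(C)(C)O2
F4 | step 3 | methyl 3-hydroxy-2,2-dimethylchroman-6-carboxylate, racemic | COC(=O)c1ccc2c(c1)CC(O)C(C)(C)O2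
F5 | step 3 | methyl 2,2-dimethyl-3-oxochroman-6-carboxylate | COC(=O)c1ccc2c(c1)CC(=O)C(C)(C)O2
F6 | step 9 | dimethyl 2-{[(3R)-3-(benzyloxy)-2,2-dimethylchroman-6-yl]methyl}malonate | COC(=O)C(Cc1ccc2c(c1)C[C@@H](OCc3ccccc3)C(C)(C)O2)C(=O)OC
F7 | step 9 | dimethyl 2-{[(3R)-3-(benzyloxy)-2,2-dimethylchroman-6-yl]methyl}-2-hydroxymalonate | COC(=O)C(O)(Cc1ccc2c(c1)C[C@@H](OCc3ccccc3)C(C)(C)O2)C(=O)OC
F8 | step 12 | 1,2-bis(benzyloxy)-4-bromobenzene | Brc1ccc(OCc2ccccc2)c(OCc2ccccc2)c1
F9 | step 12 | [3,4-bis(benzyloxy)phenyl]zinc chloride | Cl[Zn]c1ccc(OCc2ccccc2)c(OCc2ccccc2)c1
F0 | step 13 | none | none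
A1 | alternative 1 | (5S)-4-[3,4-bis(benzyloxy)phenyl]-3-methoxy-5-(methoxycarbonyl)-5-{4-[(2-methylbut-3-yn-2-yl)oxy]benzyl}furan-2(5H)-one | COC(=O)[C@@]1(Cc2ccc(OC(C)(C)C#C)cc2)OC(=O)C(OC)=C1c1ccc(OCc2ccccc2)c(OCc2ccccc2)c1
A2 | alternative 1 | (5S)-4-[3,4-bis(benzyloxy)phenyl]-5-[(2,2-dimethyl-2H-chromen-6-yl)methyl]-3-methoxy-5-(methoxycarbonyl)furan-2(5H)-one | COC(=O)[C@@]1(Cc2ccc3c(c2)C=CC(C)(C)O3)OC(=O)C(OC)=C1c1ccc(OCc2ccccc2)c(OCc2ccccc2)c1
A3 | alternative 1 | (5S)-4-[3,4-bis(benzyloxy)phenyl]-5-{[(3R,4R)-3,4-epoxy-2,2-dimethylchroman-6-yl]methyl}-3-methoxy-5-(methoxycarbonyl)furan-2(5H)-one | COC(=O)[C@@]1(Cc2ccc3c(c2)[C@H]4O[C@H]4C(C)(C)O3)OC(=O)C(OC)=C1c1ccc(OCc2ccccc2)c(OCc2ccccc2)c1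
A4 | alternative 2 | (5S)-4-[3,4-bis(benzyloxy)phenyl]-3-methoxy-5-(methoxycarbonyl)-5-(prop-2-yn-1-yl)furan-2(5H)-one | COC(=O)[C@@]1(CC#C)OC(=O)C(OC)=C1c1ccc(OCc2ccccc2)c(OCc2ccccc2)c1
A5 | alternative 2 | [({(3R)-3-(benzyloxy)-2-methylhex-5-yn-2-yl}oxy)ethynyl]tri(propan-2-yl)silane | C#CC[C@@H](OCc1ccccc1)C(C)(C)OC#C[Si](C(C)C)(C(C)C)C(C)C
A6 | alternative 2 | (5S)-4-[3,4-bis(benzyloxy)phenyl]-5-{[(3R)-3-(benzyloxy)-2,2-dimethyl-8-(triisopropylsilyl)chroman-6-yl]methyl}-3-methoxy-5-(methoxycarbonyl)furan-2(5H)-one | COC(=O)[C@@]1(Cc2cc([Si](C(C)C)(C(C)C)C(C)C)c3c(c2)C[C@@H](OCc4ccccc4)C(C)(C)O3)OC(=O)C(OC)=C1c1ccc(OCc2ccccc2)c(OCc2ccccc2)c1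
A7 | alternative 3 | (2S)-2-{[(3R)-3-(benzyloxy)-2,2-dimethylchroman-6-yl]methyl}-2-hydroxy-4-methoxybut-3-ynoic acid | OC(=O)[C@@](C#COC)(Cc1ccc2c(c1)C[C@@H](OCc3ccccc3)C(C)(C)O2)O
A8 | alternative 3 | [3,4-bis(benzyloxy)phenyl]magnesium bromide | Br[Mg]c1ccc(OCc2ccccc2)c(OCc2ccccc2)c1
A9 | alternative 3 | (2S)-3-[3,4-bis(benzyloxy)phenyl]-2-{[(3R)-3-(benzyloxy)-2,2-dimethylchroman-6-yl]methyl}-4-methoxy-5-oxo-2,5-dihydrofuran-2-carboxylic acid | OC(=O)[C@@]1(Cc2ccc3c(c2)C[C@@H](OCc4ccccc4)C(C)(C)O3)OC(=O)C(OC)=C1c1ccc(OCc2ccccc2)c(OCc2ccccc2)c1
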